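Readings and results were generated by integration with constants of no real substance; scatter was added.

The birch run, with 0.10 M substrate, gave its highest reading, 16.6% target, at 1.33 min. The oak run, at twice that charge, gave its highest reading, 14.4%, at the same time.

| flask | substrate | gas phase | remark | time |
|---|---|---|---|---|
| oak | 0.20 M | 50 mM (held) | the very flask that is asked about, followed so far |  |
| birch | 0.10 M | 50 mM (held) | run made earlier |  |
| flask | 0.20 M | 50 mM (held) |  | 50 min |

| run | time / min | target / % |
|---|---|---|
| oak | 0.333 | 7.3 |
| oak | 0.667 | 12.2 |
| oak | 1.33 | 14.4 |
| oak | 2.50 | 8.5 |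
| oak | 5.00 | 6.7 |
| oak | 10.0 | 2.1 |
| oak | 20.0 | 0 |
| birch | 0.333 | 9.4 |
| birch | 0.667 | 15.3 |
| birch | 1.33 | 16.6 |
| birch | 2.50 | 9.1 |
| birch | 5.00 | 3.5 |
| birch | 10.0 | 0 |
| birch | 20.0 | 0.3 |

(readings scatter by 1 percentage point)

- at the start none of the gas phase is in solution

- time, not beyond 50 min, at which the flask holds most target
- the amount of target, in percent of the substrate charged, at that time

The longest time needs little care: oak reads 0% at 20.0 min, earlier than the limit. The charge needs more: from birch to oak the highest reading moved by 2.2 percentage points, against a scatter of 1 point. The saturation concentration stood at 50 mM in both runs, so they show no effect of it.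

That saturation is smaller than the oak charge, so a balance of gas is worth writing, taking one gas per target. The oak peak reading then gives 0.576. This is target concentration at the peak over saturation concentration, the gas fill. Birch reads 0.332. The flask repeats oak, so the reckoning here expects about 14.4% near 1.33 min, a fill of 0.576, below one.

The forecast gives 15% at 1.1 min, higher and earlier than that, on the ground that “oak is the direct guide”.

The flask peaks at 1.22 min with 12.8%, and the forecast holds within its margins.

    substrate + dissolved gas ⇌ target (K = 9.40 M⁻¹, k = 44.0 M⁻¹ min⁻¹)
    gas phase ⇌ dissolved gas, rate k2*(csat - [dissolved gas]) (kL = 2.40 min⁻¹)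
    dissolved gas + target → over-reacted product (k = 22.0 M⁻¹ min⁻¹)
    target → over-reaction product (k = 0.970 min⁻¹)

The gas fill of the flask is 0.514, where the oak peak reading gave 0.576, with target below saturation. The neighbour with 0.80 M substrate peaks at 7.30%, a lower share than the flask. Its gas fill is 1.17, twice the oak reading of 0.576, with target above saturation. Substrate is the limiting reagent in that neighbour, with 0% left at the end. At 50.0 min the neighbour holds 30.4% over-reacted product and 69.6% over-reaction product, where the flask holds 42.0% and 58.0%.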